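**Assumption:** 2‑ethylanisole and (2E,6E)‑farnesyl bromide are taken as commercial. The quinidine‑derived catalyst in Step 6 is assumed to give the (1R,6S) epoxide; if the sense proves opposite, its quinine‑derived pseudoenantiomer is used with no other change.

The target is the syn epoxyquinol: 4‑OH cis to the oxirane oxygen, (4R,5R,6R) in cyclohexenone numbering, (1R,5R,6R) in 7‑oxabicyclo[4.1.0]heptenone numbering.

## Retrosynthetic overview

1. The carbinol comes from a site‑ and syn‑selective 1,2‑reduction of a 2,3‑epoxy‑1,4‑benzoquinone.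
2. The epoxyquinone comes from deketalisation of an epoxy p‑quinone monoketal. The oxirane and both of its stereocentres (including the quaternary one) come from a new catalytic enantioselective nucleophilic epoxidation of an achiral p‑quinone monoketal.
3. The monoketal comes from oxidative dearomatisation (PhI(OAc)2/MeOH) of 5‑ethyl‑2‑farnesyl‑4‑methoxyphenol, which fixes which oxygen becomes the C=O.
4. The aryl–farnesyl bond comes from an ortho‑metalated phenoxide (Br/Li exchange, Cu) and (E,E)‑farnesyl bromide; the phenol comes from 2‑ethylanisole.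
5. Ring order: the six‑membered carbocycle is the original benzene ring, dearomatised in Step 5; the oxirane is formed second, in Step 6.

## Route

**Step 1**
Reactants: 1, 2‑ethylanisole
Product: 2, 4‑bromo‑2‑ethylanisole
Conditions: NBS (1.05 equiv), MeCN, 0 °C → rt, dark
Reagents that add atoms: N‑bromosuccinimide, O=C1CCC(=O)N1Br
Why: Electrophilic aromatic bromination; NBS in MeCN brominates anisoles para to OMe, and the polar, dark conditions avoid benzylic bromination of the ethyl group.

**Step 2**
Reactants: 2, 4‑bromo‑2‑ethylanisole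
Product: 3, 3‑ethyl‑4‑methoxyphenol
Conditions: n‑BuLi, THF, −78 °C; B(OMe)3, −78 °C → rt; then 30% H2O2, aq NaOH, 0 °C → rt
Reagents that add atoms: hydrogen peroxide, OO (supplies the phenolic O; trimethyl borate, COB(OC)OC, is only a transient carrier)
Why: Br/Li exchange, borylation and oxidative C–B to C–O conversion (boronate oxidation) give the phenol exactly where the bromine was.

**Step 3**
Reactants: 3, 3‑ethyl‑4‑methoxyphenol
Product: 4, 2‑bromo‑5‑ethyl‑4‑methoxyphenol
Conditions: NBS (1.0 equiv), CH2Cl2, −20 → 0 °C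
Reagents that add atoms: N‑bromosuccinimide, O=C1CCC(=O)N1Br
Why: Electrophilic aromatic bromination ortho to the free OH (strongest activator, para position blocked by OMe), at the ortho site that is para to ethyl and not the one wedged between OH and ethyl.

**Step 4**
Reactants: 4, 2‑bromo‑5‑ethyl‑4‑methoxyphenol; 5, (2E,6E)‑farnesyl bromide
Product: 6, 5‑ethyl‑4‑methoxy‑2‑[(2E,6E)‑3,7,11‑trimethyldodeca‑2,6,10‑trien‑1‑yl]phenol
Conditions: NaH (1.1 equiv), Et2O–THF, 0 °C; t‑BuLi (2.1 equiv), −78 °C; CuBr·SMe2 (1.0 equiv); then 5 (1.1 equiv), −78 → 0 °C; aq NH4Cl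
Reagents that add atoms: (2E,6E)‑farnesyl bromide, BrC/C=C(\C)CC/C=C(\C)CCC=C(C)C
Why: Br/Li exchange on the phenoxide gives the C‑metalated phenoxide, whose arylcopper undergoes SN2 allylic substitution at the primary carbon of the γ,γ‑disubstituted bromide; the aryl carbon nucleophile outcompetes the phenoxide oxygen at low temperature, and the alkenes are not touched, so E,E geometry is retained.

**Step 5**
Reactants: 6, 5‑ethyl‑2‑farnesyl‑4‑methoxyphenol
Product: 7, 5‑ethyl‑4,4‑dimethoxy‑2‑[(2E,6E)‑3,7,11‑trimethyldodeca‑2,6,10‑trien‑1‑yl]cyclohexa‑2,5‑dien‑1‑one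
Conditions: PhI(OAc)2 (1.05 equiv), NaHCO3, MeOH, 0 °C, 20 min
Reagents that add atoms: methanol, CO
Why: Hypervalent‑iodine oxidative dearomatisation of a p‑methoxyphenol in MeOH gives the p‑quinone monoketal with the C=O next to the farnesyl carbon and the ketal next to the ethyl carbon; phenol oxidation is much faster than any reaction of the isolated trisubstituted alkenes.

**Step 6 (new key step)**
Reactants: 7, the p‑quinone monoketal
Product: 8, (1R,6S)‑4‑ethyl‑5,5‑dimethoxy‑1‑[(2E,6E)‑3,7,11‑trimethyldodeca‑2,6,10‑trien‑1‑yl]‑7‑oxabicyclo[4.1.0]hept‑3‑en‑2‑one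
Conditions: catalyst C* (10 mol %), cumene hydroperoxide (1.5 equiv), Cs2CO3 (solid, 1.0 equiv), toluene, −20 °C. C* is the quinidine‑derived bifunctional ammonium–urea: N‑(9‑anthracenylmethyl)‑9‑deoxy‑9‑epi‑9‑[3‑(3,5‑bis(trifluoromethyl)phenyl)ureido]quinidinium bromide.
Reagents that add atoms: cumene hydroperoxide, CC(C)(OO)c1ccccc1 (delivers one O)
Why: Proposed new method: catalytic enantioselective Weitz–Scheffer epoxidation of a 2‑alkyl p‑quinone monoketal under bifunctional ammonium–urea phase‑transfer catalysis — the chiral ammonium ion‑pairs with cumyl‑OO⁻ while the urea hydrogen‑bonds the dienone C=O and then the dienolate, so the peroxide adds to C‑3 (the only β‑CH; the ethyl‑bearing β‑carbon is deactivated and the farnesyl alkenes are inert to a nucleophilic oxidant) on the face left open by the catalyst, and the enolate closes by 3‑exo‑tet displacement of cumyl alkoxide on the same face, forming the cis‑fused oxirane and both stereocentres (quaternary C‑1 R, C‑6 S) in one operation; the closest known reaction types are cinchona‑ammonium phase‑transfer epoxidation of chalcones and 2‑alkyl‑1,4‑naphthoquinones and the stoichiometric tartrate‑mediated epoxidation of quinone monoketals.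

**Step 7**
Reactants: 8, the epoxy ketal
Product: 9, (1R,6S)‑4‑ethyl‑1‑[(2E,6E)‑3,7,11‑trimethyldodeca‑2,6,10‑trien‑1‑yl]‑7‑oxabicyclo[4.1.0]hept‑3‑ene‑2,5‑dione
Conditions: montmorillonite K10, wet CH2Cl2, rt
Reagents that add atoms: water, O
Why: Mild heterogeneous acid‑catalysed ketal hydrolysis of the kind used for epoxy quinone dimethyl ketals; the oxirane and trisubstituted alkenes are expected to survive, and no stereocentre is involved.

**Step 8**
Reactants: 9, the epoxyquinone
Product: 10, (1R,5R,6R)‑4‑ethyl‑5‑hydroxy‑1‑[(2E,6E)‑3,7,11‑trimethyldodeca‑2,6,10‑trien‑1‑yl]‑7‑oxabicyclo[4.1.0]hept‑3‑en‑2‑one (target)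
Conditions: NaBH4 (0.5 equiv), CeCl3·7H2O (1.1 equiv), MeOH, −78 °C; aq NH4Cl
Reagents that add atoms: none
Why: Luche 1,2‑reduction is expected to occur at the C‑5 carbonyl, which is more electrophilic (ethyl is α to it but β to the C‑2 carbonyl) and less hindered (flanked by the epoxide CH, whereas C‑2 is flanked by the quaternary carbon whose farnesyl CH2 blocks the face anti to the oxirane); hydride adds anti to the epoxide oxygen, giving the cis (syn) epoxy alcohol, 5R.

## Compound list

1 | 2‑ethylanisole | CCc1ccccc1OC | starting material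
2 | 4‑bromo‑2‑ethylanisole | CCc1cc(Br)ccc1OC | intermediate
3 | 3‑ethyl‑4‑methoxyphenol | CCc1cc(O)ccc1OC | intermediate
4 | 2‑bromo‑5‑ethyl‑4‑methoxyphenol | CCc1cc(O)c(Br)cc1OC | intermediate
5 | (2E,6E)‑farnesyl bromide | BrC/C=C(\C)CC/C=C(\C)CCC=C(C)C | starting material
6 | 5‑ethyl‑4‑methoxy‑2‑[(2E,6E)‑farnesyl]phenol | CCc1cc(O)c(C/C=C(\C)CC/C=C(\C)CCC=C(C)C)cc1OC | intermediate
7 | 5‑ethyl‑4,4‑dimethoxy‑2‑[(2E,6E)‑farnesyl]cyclohexa‑2,5‑dien‑1‑one | CCC1=CC(=O)C(C/C=C(\C)CC/C=C(\C)CCC=C(C)C)=CC1(OC)OC | intermediate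
8 | (1R,6S)‑4‑ethyl‑5,5‑dimethoxy‑1‑[(2E,6E)‑farnesyl]‑7‑oxabicyclo[4.1.0]hept‑3‑en‑2‑one | CCC1=CC(=O)[C@]2(C/C=C(\C)CC/C=C(\C)CCC=C(C)C)O[C@@H]2C1(OC)OC | intermediate
9 | (1R,6S)‑4‑ethyl‑1‑[(2E,6E)‑farnesyl]‑7‑oxabicyclo[4.1.0]hept‑3‑ene‑2,5‑dione | CCC1=CC(=O)[C@]2(C/C=C(\C)CC/C=C(\C)CCC=C(C)C)O[C@@H]2C1=O | intermediate
10 | (1R,5R,6R)‑4‑ethyl‑5‑hydroxy‑1‑[(2E,6E)‑farnesyl]‑7‑oxabicyclo[4.1.0]hept‑3‑en‑2‑one | CCC1=CC(=O)[C@]2(C/C=C(\C)CC/C=C(\C)CCC=C(C)C)O[C@@H]2[C@@H]1O | target

## Summary

Total steps: 8. Longest linear sequence: 8 (from 2‑ethylanisole; farnesyl bromide enters in Step 4).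

Three steps most likely to fail:

1. **Step 6 (proposed new asymmetric epoxidation).** Risks are insufficient ee, the wrong facial sense, or slow turnover on the hindered α‑branched enone arm. Fallback with known chemistry: stoichiometric reagent control by tartrate‑mediated nucleophilic epoxidation of 7 (trityl hydroperoxide, NaHMDS, diisopropyl tartrate of the appropriate hand, toluene, −50 °C), a method established for alkyl/prenyl‑substituted quinone monoketals.

2. **Step 8 (site‑ and face‑selective reduction).** Risks are competing reduction at C‑2 or formation of the anti epimer. Fallback: switch from substrate control to catalyst control with a CBS oxazaborolidine/catecholborane reduction, using the α‑ethyl enone arm as the large group and the antipode matched to attack anti to the oxirane. If the anti alcohol still dominates, correct it by Mitsunobu inversion (p‑nitrobenzoic acid, DIAD, PPh3, then mild methanolysis).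

3. **Step 4 (aryl–farnesyl bond).** Risks are O‑allylation, SN2′ attack and Wurtz‑type homocoupling of the bromide. Fallback: protect 4 as its MOM ether and form the bond by Pd‑catalysed Stille coupling with (2E,6E)‑farnesyltributylstannane (Pd2(dba)3/P(t‑Bu)3, CsF, dioxane), then remove MOM with PPTS in warm t‑BuOH to return to 6.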